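The constants used here were set for the occasion; what happens was integrated by code.

A neighbour of this flask carries 0.34 M of free catalyst, so I asked first what catalyst buys here.

starting material 2.0 M; gas phase 200 mM (held); free catalyst 200 mM; time 12 h

    starting material + target → side product (k1 = 0.0052 M⁻¹ min⁻¹)
    dissolved gas + free catalyst → spent catalyst (k2 = 0.029 M⁻¹ min⁻¹)
    starting material + dissolved gas + free catalyst → free catalyst + target (k3 = 0.12 M⁻² min⁻¹)
    gas phase ⇌ dissolved gas, rate k4*(csat - [dissolved gas]) (k4 = 0.066 min⁻¹, csat = 200 mM)

- in percentages every species weighs as the starting material in it: one side product counts as two
- at the start none of the gas is dissolved
- run time (flask): 12 h

* how much target there is at 12 h, in percent of the starting material charged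
* the change that raises the amount of target at 12 h, in percent of the starting material charged most ("none" if none brings more than 2 percentage points) (ash / birch / cedar / none)
* amount of target at 12 h, in percent of the starting material charged, after birch

- ash: doubling the saturation concentration of gas phase, all else as stated
- birch: doubling the amount of free catalyst, all else as stated
- cedar: doubling the transfer coefficient of step 4, all else as stated

I drew the target curve by hand. It starts flat, with no gas dissolved. Dissolved gas climbs for about 15.2 min, then knees near 0.110 M, which gives target a slope of 0.00529 M min⁻¹. Dissolved gas stands in both catalyst steps, so it cancels from their ratio: at the charged [starting material], 8.28 target form per free catalyst lost, the turnover number. Target peaks where making meets use by the side step, at [target] = k3[dissolved gas][free catalyst]/k1. That is 0.509 M with the charged catalyst, and it sinks as catalyst dies. The side draw rises from nothing to equal making at that crossing, so I replaced it by its mean, 0.5, and charged each target 1.50 starting material. The falling [starting material] then gives a budget of 0.948 M target made. Afterwards target and starting material fall one for one, so their difference stays at 0.104 M while their ratio grows exponentially. That leaves 8.15%. Doubled catalyst budgets 1.22 M, which ends at 25.2%. Ash and cedar act on the gas, which the budget doesn't contain, so I chose birch.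

The forecast gave 8.3%, birch and 23.6%, holding that “Catalyst death still caps formation near 1.1 M”.

The flask gave 8.50%, birch and 24.2%: birch added 16 percentage points, ash 1.4 points, cedar 0.011 points. The main reason target ended at this level in this flask is the reaction of starting material + target to side product: with that step taken away, target at 12 h stood at 55.2% against 8.50%, a difference of 47 points. The forecast's choice turned in one further run: with the reaction of dissolved gas + free catalyst to spent catalyst taken away, which is a part of the story, target reached 30.7% and birch no longer came out best.

In the neighbour with 0.34 M of free catalyst, the same turnover number budgets 1.17 M, which leaves 21.3%. The computed result there is 19.8%.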